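## Retrosynthetic overview

- Target ⇒ ester C–O bond (last step): (−)-lariciresinol + (R)-2-methylbutanoic acid.
- (−)-Lariciresinol ⇒ C7–O bond of the only ring (the tetrahydrofuran): a p-quinone methide of (S,S)-(+)-secoisolariciresinol is trapped by its γ'-hydroxyl, the same ring-closing event as in lignan biosynthesis. The C2 symmetry of the diol makes both ends equivalent.
- (S,S)-Secoisolariciresinol ⇒ C8–C8' bond: auxiliary-controlled oxidative dimerisation of an Evans imide enolate of dihydroferulic acid, the laboratory counterpart of the dirigent-controlled 8–8' radical coupling.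
- Ring order: one ring only, closed in the penultimate step. The phenol is masked and unmasked inside steps 1 and 3, so there are no separate protecting-group steps.

Assumption: (R)-2-methylbutanoic acid is bought as the single enantiomer. The target SMILES was read as (2R) in the acyl group and (7R,8S,8'S) in the lignan core, i.e. the (−)-lariciresinol series.

## Route

Step 1
Reactants: 1 3-(4-hydroxy-3-methoxyphenyl)propanoic acid (dihydroferulic acid); 2 (4R)-4-benzyl-1,3-oxazolidin-2-one
Product: 4 (4R)-4-benzyl-3-{3-[3-methoxy-4-(pivaloyloxy)phenyl]propanoyl}-1,3-oxazolidin-2-one, via mixed pivalic anhydride 3 (not isolated)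
Conditions: PivCl (2.3 equiv), Et3N (3.5 equiv), THF, −20 → 0 °C; then LiCl (1.1 equiv), 2 (1.1 equiv), rt
Reagents that add atoms: pivaloyl chloride, CC(C)(C)C(=O)Cl
Why: Mixed-anhydride N-acylation of an Evans oxazolidinone (LiCl/Et3N variant), in which PivCl turns the acid into its mixed pivalic anhydride and caps the phenol as the pivalate in the same pot, and 2 then attacks the unhindered carbonyl of the anhydride; no new stereocentre.

Step 2
Reactants: 4 (two molecules)
Product: 6 (2S,3S)-1,4-bis[(4R)-4-benzyl-2-oxo-1,3-oxazolidin-3-yl]-2,3-bis{[3-methoxy-4-(pivaloyloxy)phenyl]methyl}butane-1,4-dione, via lithium Z-enolate 5 (not isolated)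
Conditions: LiN(iPr)2 (1.05 equiv, commercial solution), THF, −78 °C; then TiCl4 (1.1 equiv), −78 °C → rt
Reagents that add atoms: none
Why: Oxidative homocoupling of a chiral imide enolate, in which TiCl4 takes over the chelated Z-enolate 5 and one-electron transfer to tetravalent titanium (leaving trivalent titanium) lets two α-carbons join, each on the face opposite the 4-benzyl group of its (R)-auxiliary, which sets both new centres as S; the meso and R,R isomers are diastereomers of 6 and are removed by chromatography or crystallisation.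

Step 3
Reactants: 6 the bis-imide described in step 2
Product: 7 (+)-secoisolariciresinol [(2S,3S)-2,3-bis(4-hydroxy-3-methoxybenzyl)butane-1,4-diol]
Conditions: LiAlH4 (6 equiv), THF, 0 °C → rt; aqueous work-up at pH 5
Reagents that add atoms: none
Why: Hydride reduction, in which LiAlH4 reduces the two exocyclic imide carbonyls to primary alcohols with release of the auxiliary and cleaves both aryl pivalates in the same operation, reduction being much faster than enolisation so that both S centres are kept.

Step 4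
Reactants: 7 (+)-secoisolariciresinol
Product: 9 (−)-lariciresinol [4-[(2R,3S,4S)-4-(4-hydroxy-3-methoxybenzyl)-3-(hydroxymethyl)oxolan-2-yl]-2-methoxyphenol], via p-quinone methide 8 (not isolated)
Conditions: DDQ (1.0 equiv, added over 1 h), 1,4-dioxane (0.02 M), 15 °C → rt; precipitated DDQH2 filtered off
Reagents that add atoms: none
Why: Biomimetic quinone-methide cycloetherification (DDQ benzylic dehydrogenation of a 4-alkylphenol, then 5-exo oxa-Michael addition), in which hydride loss from either of the two homotopic benzylic CH2 groups gives the same quinone methide 8, the only hydroxyl that can reach it through a five-membered transition state (O9') closes the ring, and the aryl group goes trans to the neighbouring CH2OH so that C7 (oxolane C2) is formed as R while the 3,4-cis relationship is already fixed by the S,S centres.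

Step 5
Reactants: 9 (−)-lariciresinol; 10 (2R)-2-methylbutanoic acid
Product: 11 [(2R,3S,4S)-2-(4-hydroxy-3-methoxyphenyl)-4-(4-hydroxy-3-methoxybenzyl)oxolan-3-yl]methyl (2R)-2-methylbutanoate (target)
Conditions: 10 (1.1 equiv), PPh3 (1.3 equiv), DIAD (1.3 equiv), THF, 0 °C → rt
Reagents that add atoms: none
Why: Chemoselective Mitsunobu esterification, in which only the carboxylic acid is acidic enough to drive the redox condensation and its carboxylate displaces the phosphonium-activated primary hydroxyl, so the two phenols stay free; the substitution occurs at a CH2 and the acid reacts as a nucleophile, so neither the ring centres nor the (R) α-centre of the acyl group can be scrambled.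

## Compound list

1 | 3-(4-hydroxy-3-methoxyphenyl)propanoic acid (dihydroferulic acid) | COc1cc(CCC(=O)O)ccc1O | starting material
2 | (4R)-4-benzyl-1,3-oxazolidin-2-one | O=C1N[C@H](Cc2ccccc2)CO1 | starting material
3 | 3-[3-methoxy-4-(pivaloyloxy)phenyl]propanoic pivalic anhydride | COc1cc(CCC(=O)OC(=O)C(C)(C)C)ccc1OC(=O)C(C)(C)C | intermediate
4 | (4R)-4-benzyl-3-{3-[3-methoxy-4-(pivaloyloxy)phenyl]propanoyl}-1,3-oxazolidin-2-one | COc1cc(CCC(=O)N2[C@H](Cc3ccccc3)COC2=O)ccc1OC(=O)C(C)(C)C | intermediate
5 | lithium (Z)-enolate of 4 | [Li]O/C(=C\Cc1ccc(OC(=O)C(C)(C)C)c(OC)c1)N1[C@H](Cc2ccccc2)COC1=O | intermediate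
6 | (2S,3S)-1,4-bis[(4R)-4-benzyl-2-oxo-1,3-oxazolidin-3-yl]-2,3-bis{[3-methoxy-4-(pivaloyloxy)phenyl]methyl}butane-1,4-dione | O=C([C@@H](Cc1ccc(OC(=O)C(C)(C)C)c(OC)c1)[C@H](Cc1ccc(OC(=O)C(C)(C)C)c(OC)c1)C(=O)N1[C@H](Cc2ccccc2)COC1=O)N1[C@H](Cc2ccccc2)COC1=O | intermediate
7 | (+)-secoisolariciresinol, (2S,3S)-2,3-bis(4-hydroxy-3-methoxybenzyl)butane-1,4-diol | OC[C@@H](Cc1ccc(O)c(OC)c1)[C@H](Cc1ccc(O)c(OC)c1)CO | intermediate
8 | p-quinone methide of 7 (one benzyl group dehydrogenated to a (3-methoxy-4-oxocyclohexa-2,5-dien-1-ylidene)methyl group; both stereocentres as in 7) | OC[C@@H](C=C1C=CC(=O)C(OC)=C1)[C@H](Cc1ccc(O)c(OC)c1)CO | intermediate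
9 | (−)-lariciresinol, 4-[(2R,3S,4S)-4-(4-hydroxy-3-methoxybenzyl)-3-(hydroxymethyl)oxolan-2-yl]-2-methoxyphenol | OC[C@@H]1[C@H](Cc2ccc(O)c(OC)c2)CO[C@H]1c1ccc(O)c(OC)c1 | intermediate
10 | (2R)-2-methylbutanoic acid | CC[C@@H](C)C(=O)O | starting material
11 | [(2R,3S,4S)-2-(4-hydroxy-3-methoxyphenyl)-4-(4-hydroxy-3-methoxybenzyl)oxolan-3-yl]methyl (2R)-2-methylbutanoate | CC[C@@H](C)C(=O)OC[C@@H]1[C@H](Cc2ccc(O)c(OC)c2)CO[C@H]1c1ccc(O)c(OC)c1 | target

## Step count and risks

Total steps: 5. Longest linear sequence: 5 (1 → 4 → 6 → 7 → 9 → 11).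

**Most likely to fail, in order:**

**Step 4 (DDQ quinone-methide cyclisation).** The risks are:
- over-oxidation of 9 at its second benzylic CH2 or at C7–H;
- C-trapping of the quinone methide by the other arene to give an aryltetralin if the medium turns acidic;
- tautomerisation of 8 to a styrene, which would erase C8;
- some of the C7 epimer.

Fallback: it sets out from 7 and comes back at 9. With DDQ (2.2 equiv) both benzylic positions are oxidised and both quinone methides are trapped, which gives the C2-symmetric furofuran (−)-pinoresinol F1. Partial hydrogenolysis (H2, 1 atm, Pd/C, EtOAc/MeOH, stopped near one equivalent of H2) then cleaves one benzylic C–O bond to give 9. This moves the selectivity problem from the oxidation to the reduction, where the over-reduced product is 7 itself and is recycled.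

**Step 2 (oxidative enolate dimerisation).** The risks are a moderate yield, incomplete facial control (meso and R,R dimers), and attack on the aryl pivalate. Fallback: it sets out from 4 and comes back at 7, building the two centres one after the other by polar chemistry.
- The sodium enolate of 4 (NaN(SiMe3)2, THF, −78 °C) is alkylated with tert-butyl bromoacetate to give tert-butyl (3S)-4-[(4R)-4-benzyl-2-oxo-1,3-oxazolidin-3-yl]-3-{[3-methoxy-4-(pivaloyloxy)phenyl]methyl}-4-oxobutanoate F2.
- LiBH4 reduction of the imide and TsOH-catalysed lactonisation give (4S)-4-{[3-methoxy-4-(pivaloyloxy)phenyl]methyl}oxolan-2-one F3.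
- The lithium enolate of F3 (LiN(SiMe3)2, THF, −78 °C) is alkylated trans to the C4 substituent with 4-(benzyloxy)-3-methoxybenzyl bromide F4 (from the commercial benzyl alcohol and PBr3). This gives (3S,4S)-3-{[4-(benzyloxy)-3-methoxyphenyl]methyl}-4-{[3-methoxy-4-(pivaloyloxy)phenyl]methyl}oxolan-2-one F5.
- LiAlH4 opens the lactone and removes the pivalate to give (2S,3S)-2-{[4-(benzyloxy)-3-methoxyphenyl]methyl}-3-[(4-hydroxy-3-methoxyphenyl)methyl]butane-1,4-diol F6.
- H2, Pd/C removes the benzyl ether to give 7.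

**Step 5 (Mitsunobu on the unprotected triol).** The risks are competing O-alkylation of a phenol and slow reaction at the β-branched primary alcohol. Fallback: it sets out from 9 and comes back at 11. All three hydroxyls are acylated with 10 (3.5 equiv, EDC·HCl, DMAP, CH2Cl2) to give the tris[(2R)-2-methylbutanoate] of (−)-lariciresinol F7. The two aryl esters are then cleaved selectively by aminolysis with pyrrolidine (CH2Cl2, 0 °C), which leaves the alkyl ester and gives 11.

Further compounds
F1 | step 4 | (−)-pinoresinol, 4,4'-[(1R,3aS,4R,6aS)-tetrahydro-1H,3H-furo[3,4-c]furan-1,4-diyl]bis(2-methoxyphenol) | O1C[C@@H]2[C@H]([C@@H]1c1ccc(O)c(OC)c1)CO[C@H]2c1ccc(O)c(OC)c1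
F2 | step 2 | tert-butyl (3S)-4-[(4R)-4-benzyl-2-oxo-1,3-oxazolidin-3-yl]-3-{[3-methoxy-4-(pivaloyloxy)phenyl]methyl}-4-oxobutanoate | CC(C)(C)OC(=O)C[C@H](Cc1ccc(OC(=O)C(C)(C)C)c(OC)c1)C(=O)N1[C@H](Cc2ccccc2)COC1=O
F3 | step 2 | (4S)-4-{[3-methoxy-4-(pivaloyloxy)phenyl]methyl}oxolan-2-one | O=C1C[C@H](Cc2ccc(OC(=O)C(C)(C)C)c(OC)c2)CO1
F4 | step 2 | 4-(benzyloxy)-3-methoxybenzyl bromide | COc1cc(CBr)ccc1OCc1ccccc1
F5 | step 2 | (3S,4S)-3-{[4-(benzyloxy)-3-methoxyphenyl]methyl}-4-{[3-methoxy-4-(pivaloyloxy)phenyl]methyl}oxolan-2-one | O=C1[C@@H](Cc2ccc(OCc3ccccc3)c(OC)c2)[C@H](Cc2ccc(OC(=O)C(C)(C)C)c(OC)c2)CO1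
F6 | step 2 | (2S,3S)-2-{[4-(benzyloxy)-3-methoxyphenyl]methyl}-3-[(4-hydroxy-3-methoxyphenyl)methyl]butane-1,4-diol | OC[C@@H](Cc1ccc(OCc2ccccc2)c(OC)c1)[C@H](Cc1ccc(O)c(OC)c1)CO
F7 | step 5 | (−)-lariciresinol tris[(2R)-2-methylbutanoate] | CC[C@@H](C)C(=O)OC[C@@H]1[C@H](Cc2ccc(OC(=O)[C@H](C)CC)c(OC)c2)CO[C@H]1c1ccc(OC(=O)[C@H](C)CC)c(OC)c1
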